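Daucane numbering: cyclopentane C1–C5, cycloheptene C1/C5–C10. Everything rests on the C3–C4 bond. The tertiary carbinol C4 (OH, isopropyl) lies β to oxygenated C2, so the cyclopentane is an aldol retron. The key step closes it on a finished cycloheptadienone that bears an acetyl group (C2, C3) on quaternary C1 and an isobutyryl group (C4) on C5, trans to each other. One operation should give the trans-hydroazulene and the C4 carbinol. Only C6 is set by catalysis (glyoxylate-ene reaction). It relays to C5 and C1 in one conjugate addition–aldol event. The C4 hydroxyl then directs reduction at C2, and the C1 methyl group steers reduction at C10.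

Key step: step 11

Remark on numbering: C1 is the quaternary fusion carbon (CH3), C2 CH–OAc, C3 CH2, C4 C(OH)(iPr), C5 the fusion CH, C6 CH–OAng, C7 CH2, C8 =C(CH3), C9 =CH and C10 CH–OBz. All intermediates keep these numbers. β is the ring face of the C1 methyl group and α the opposite face. The target is 2α-OAc, 4β-OH, 5α-H, 6α-OAng, 10β-OBz, which is (1R,2S,4R,5S,6S,10S).
Remark on undefined centers: stereocenters that a later step erases (in 8, 9, 10, 17 and 19) are left undefined in the SMILES.

Step 1
Reactants: 1 2-methylpropene (isobutene); 2 ethyl glyoxylate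
Product: 3 ethyl (S)-2-hydroxy-4-methylpent-4-enoate
Conditions: (S)-BINOL (10 mol %), TiCl2(OiPr)2 (10 mol %), 4 Å molecular sieves, CH2Cl2, −30 °C
Reagents that add atoms: none
Why: Catalytic asymmetric carbonyl-ene (glyoxylate-ene) reaction, in which the (S)-BINOL–titanium Lewis acid binds the aldehyde of 2 and leaves one face open to 1, which should set C6 as S.

Step 2
Reactants: 3 ethyl (S)-2-hydroxy-4-methylpent-4-enoate
Product: 4 ethyl (S)-2-(tert-butyldimethylsilyloxy)-4-methylpent-4-enoate
Conditions: TBSCl, imidazole, DMF, rt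
Reagents that add atoms: tert-butyldimethylsilyl chloride, CC(C)(C)[Si](C)(C)Cl
Why: Standard silyl ether protection of a secondary alcohol, which does not touch C6.

Step 3
Reactants: 4 ethyl (S)-2-(tert-butyldimethylsilyloxy)-4-methylpent-4-enoate
Product: 5 (S)-2-(tert-butyldimethylsilyloxy)-4-methylpent-4-enal
Conditions: iBu2AlH (1.05 equiv), CH2Cl2, −78 °C; aq. potassium sodium tartrate
Reagents that add atoms: none
Why: Partial reduction of an ester to the aldehyde with iBu2AlH at low temperature, under which the α-silyloxy center C6 is not enolised.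

Step 4
Reactants: 5 (S)-2-(tert-butyldimethylsilyloxy)-4-methylpent-4-enal; 6 pent-1-en-3-one (ethyl vinyl ketone)
Product: 8 (6S)-6-(tert-butyldimethylsilyloxy)-5-hydroxy-4,8-dimethylnona-1,8-dien-3-one, via lithium enolate 7 (not isolated)
Conditions: LiN(iPr)2, THF, −78 °C, 6; then 5, −78 °C; AcOH quench at −78 °C
Reagents that add atoms: none
Why: Lithium enolate aldol addition, in which kinetic deprotonation of the ethyl CH2 of 6 gives 7, which adds to the aldehyde faster than C6 can epimerise; the two new centers (C1, C5) are erased in step 6.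

Step 5
Reactants: 8 (6S)-6-(tert-butyldimethylsilyloxy)-5-hydroxy-4,8-dimethylnona-1,8-dien-3-one
Product: 9 (5S)-5-(tert-butyldimethylsilyloxy)-6-hydroxy-3,7-dimethylcyclohept-2-en-1-one
Conditions: second-generation Grubbs catalyst (5 mol %), CH2Cl2 (2 mM), reflux
Reagents that add atoms: none
Why: Ring-closing metathesis of the vinyl ketone with the 1,1-disubstituted alkene closes the seven-membered ring as the trisubstituted C8=C9 enone, driven by loss of ethene at high dilution.

Step 6
Reactants: 9 (5S)-5-(tert-butyldimethylsilyloxy)-6-hydroxy-3,7-dimethylcyclohept-2-en-1-one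
Product: 11 (S)-4-(tert-butyldimethylsilyloxy)-2,6-dimethylcyclohepta-2,6-dien-1-one, via mesylate 10 (not isolated)
Conditions: MsCl, Et3N (excess), CH2Cl2, 0 °C to rt
Reagents that add atoms: none
Why: Mesylation and E1cB elimination of a β-hydroxy ketone, in which the ring enforces the cis C1=C5 geometry that an open-chain dehydration would not give and the mild amine base limits further loss of the C6 silyloxy group.

Step 7
Reactants: 12 3-methylbut-1-yne
Product: 13 2-bromo-3-methylbut-1-ene
Conditions: Et4N[HBr2], CH2Cl2, 40 °C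
Reagents that add atoms: tetraethylammonium hydrogen dibromide, CC[N+](CC)(CC)CC.Br.[Br-]
Why: Markovnikov hydrobromination of a terminal alkyne with a hydrogen dibromide salt, which should stop at the 2-bromoalk-1-ene.

Step 8
Reactants: 11 (S)-4-(tert-butyldimethylsilyloxy)-2,6-dimethylcyclohepta-2,6-dien-1-one; 13 2-bromo-3-methylbut-1-ene; 14 acetaldehyde
Product: 17 (5S,6S,7R)-5-(tert-butyldimethylsilyloxy)-7-(1-hydroxyethyl)-3,7-dimethyl-6-(3-methylbut-1-en-2-yl)cyclohept-2-en-1-one, via Grignard reagent 15 (not isolated), via magnesium enolate 16 (not isolated)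
Conditions: 13, Mg, THF; then CuBr·SMe2 (15 mol %), 11, THF–Me2S, −78 to −40 °C; then 14, −78 °C; AcOH quench at −78 °C
Reagents that add atoms: none
Why: Copper-catalysed conjugate addition of a Grignard reagent with aldol trapping (three-component coupling): the organocopper species attacks the unsubstituted β-carbon C5 rather than methyl-bearing C8 and does so anti to the 6α-silyloxy group, and enolate 16 then takes up acetaldehyde at C1 anti to the new 5β-alkenyl group, which sets C5 and quaternary C1 in one event (the carbinol center is erased in step 9).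

Step 9
Reactants: 17 (5S,6S,7R)-5-(tert-butyldimethylsilyloxy)-7-(1-hydroxyethyl)-3,7-dimethyl-6-(3-methylbut-1-en-2-yl)cyclohept-2-en-1-one
Product: 18 (5S,6S,7R)-7-acetyl-5-(tert-butyldimethylsilyloxy)-3,7-dimethyl-6-(3-methylbut-1-en-2-yl)cyclohept-2-en-1-one
Conditions: Dess–Martin periodinane, CH2Cl2, rt
Reagents that add atoms: none
Why: Dess–Martin oxidation of the hindered secondary alcohol under neutral conditions, which avoids retro-aldol cleavage at quaternary C1.

Step 10
Reactants: 18 (5S,6S,7R)-7-acetyl-5-(tert-butyldimethylsilyloxy)-3,7-dimethyl-6-(3-methylbut-1-en-2-yl)cyclohept-2-en-1-one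
Product: 20 (5S,6S,7R)-7-acetyl-5-(tert-butyldimethylsilyloxy)-3,7-dimethyl-6-(2-methylpropanoyl)cyclohept-2-en-1-one, via ozonide 19 (not isolated)
Conditions: O3, CH2Cl2, −78 °C (Sudan Red 7B end point); then Me2S, −78 °C to rt
Reagents that add atoms: ozone, [O-][O+]=O
Why: Chemoselective ozonolysis, in which the isolated 1,1-disubstituted alkene reacts much faster than the electron-poor C8=C9 enone and reduction of ozonide 19 with Me2S unmasks the C4 isopropyl ketone.

Step 11
Reactants: 20 (5S,6S,7R)-7-acetyl-5-(tert-butyldimethylsilyloxy)-3,7-dimethyl-6-(2-methylpropanoyl)cyclohept-2-en-1-one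
Product: 23 6α-(tert-butyldimethylsilyloxy)-4β-hydroxy-5αH-dauc-8-ene-2,10-dione, via lithium enolate 21 (not isolated), via lithium aldolate 22 (not isolated)
Conditions: LiN(SiMe3)2 (1.05 equiv), THF, −78 to −40 °C; AcOH quench at −78 °C
Reagents that add atoms: none
Why: The base removes a proton from the only unhindered α-position, the C3 methyl group of the C1 acetyl, to give enolate 21, whose C3 adds to the C4 isopropyl ketone to give aldolate 22, which is protonated cold to 23. This is an intramolecular aldol addition of a 1,4-diketone, stopped at the β-hydroxy ketone stage. The cyclopentane closes in the 5-(enolexo)-exo-trig mode between two acyl groups that already stand trans on C1 and C5, so the trans ring fusion (1β-CH3, 5α-H) is inherited and neither fusion carbon is touched. The one new stereocenter, C4, is controlled by the ring: the isopropyl group should take the α face next to the small H5, and the oxygen the β face next to C6 and the C1 methyl group, which avoids an eclipsing contact between the isopropyl group and C6 with its silyl ether. The step needs site-selective enolisation (the CH3 against the tertiary C5–H and C11–H and the vinylogous C7–H) and must lose neither the C6 silyloxy group nor water. Kinetic deprotonation with one equivalent of a bulky amide at −78 °C, the fast five-membered closure and the cold acidic quench should secure this.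

Step 12
Reactants: 23 6α-(tert-butyldimethylsilyloxy)-4β-hydroxy-5αH-dauc-8-ene-2,10-dione
Product: 25 6α-(tert-butyldimethylsilyloxy)-2α,4β-dihydroxy-5αH-dauc-8-en-10-one, via alkoxyborohydride 24 (not isolated)
Conditions: Me4N[BH(OAc)3], MeCN–AcOH, −20 °C
Reagents that add atoms: none
Why: Hydroxyl-directed Evans–Saksena reduction, in which the 4β-hydroxyl exchanges onto boron to give 24, which delivers hydride to the β face of the C2 ketone and so gives the 2α-alcohol (1,3-anti diol), while the C10 enone has no hydroxyl in reach and is left untouched.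

Step 13
Reactants: 25 6α-(tert-butyldimethylsilyloxy)-2α,4β-dihydroxy-5αH-dauc-8-en-10-one
Product: 26 2α-acetoxy-6α-(tert-butyldimethylsilyloxy)-4β-hydroxy-5αH-dauc-8-en-10-one
Conditions: Ac2O, pyridine, DMAP (cat.), CH2Cl2, 0 °C to rt
Reagents that add atoms: acetic anhydride, CC(=O)OC(C)=O
Why: DMAP-catalysed acetylation of the secondary 2α-alcohol, in which the tertiary and flanked C4 hydroxyl is too hindered to react.

Step 14
Reactants: 26 2α-acetoxy-6α-(tert-butyldimethylsilyloxy)-4β-hydroxy-5αH-dauc-8-en-10-one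
Product: 27 2α-acetoxy-6α-(tert-butyldimethylsilyloxy)-5αH-dauc-8-ene-4β,10β-diol
Conditions: NaBH4, CeCl3·7H2O, MeOH, −78 to −20 °C
Reagents that add atoms: none
Why: Luche 1,2-reduction of the enone, in which hydride should approach C10 from the α face, away from the axial 1β-methyl group on the neighbouring carbon, to give the 10β-allylic alcohol with the acetate intact.

Step 15
Reactants: 27 2α-acetoxy-6α-(tert-butyldimethylsilyloxy)-5αH-dauc-8-ene-4β,10β-diol
Product: 28 2α-acetoxy-10β-benzoyloxy-6α-(tert-butyldimethylsilyloxy)-5αH-dauc-8-en-4β-ol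
Conditions: BzCl, pyridine, DMAP (cat.), CH2Cl2, rt
Reagents that add atoms: benzoyl chloride, O=C(Cl)c1ccccc1
Why: DMAP-catalysed benzoylation of the only free secondary alcohol, with the tertiary C4 hydroxyl again inert.

Step 16
Reactants: 28 2α-acetoxy-10β-benzoyloxy-6α-(tert-butyldimethylsilyloxy)-5αH-dauc-8-en-4β-ol
Product: 29 2α-acetoxy-10β-benzoyloxy-5αH-dauc-8-ene-4β,6α-diol
Conditions: HF·pyridine, excess pyridine, THF, 0 °C to rt
Reagents that add atoms: none
Why: Fluoride-mediated cleavage of the silyl ether with buffered HF·pyridine, mild enough for the acetate, the allylic benzoate and the tertiary alcohol and not basic enough to promote acyl migration.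

Step 17
Reactants: 29 2α-acetoxy-10β-benzoyloxy-5αH-dauc-8-ene-4β,6α-diol; 30 angelic acid
Product: 32 2α-acetoxy-6α-angeloyloxy-10β-benzoyloxy-5αH-dauc-8-en-4β-ol (CNP0248576.1), via mixed anhydride 31 (not isolated)
Conditions: 30, 2,4,6-trichlorobenzoyl chloride, Et3N, toluene, rt; then 29, 80 °C
Reagents that add atoms: none
Why: Yamaguchi-type esterification through mixed anhydride 31 without a nucleophilic catalyst, chosen because it acylates hindered secondary alcohols with angelic acid without Z-to-E isomerisation to the tiglate, while the tertiary C4 hydroxyl stays free.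

Compound list
1 | 2-methylpropene (isobutene) | CC(C)=C | starting material
2 | ethyl glyoxylate | CCOC(=O)C=O | starting material
3 | ethyl (S)-2-hydroxy-4-methylpent-4-enoate | CCOC(=O)[C@@H](O)CC(C)=C | intermediate
4 | ethyl (S)-2-(tert-butyldimethylsilyloxy)-4-methylpent-4-enoate | CCOC(=O)[C@@H](O[Si](C)(C)C(C)(C)C)CC(C)=C | intermediate
5 | (S)-2-(tert-butyldimethylsilyloxy)-4-methylpent-4-enal | O=C[C@@H](O[Si](C)(C)C(C)(C)C)CC(C)=C | intermediate
6 | pent-1-en-3-one (ethyl vinyl ketone) | CCC(=O)C=C | starting material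
7 | lithium penta-1,3-dien-3-olate (lithium enolate of 6) | CC=C(O[Li])C=C | intermediate
8 | (6S)-6-(tert-butyldimethylsilyloxy)-5-hydroxy-4,8-dimethylnona-1,8-dien-3-one | C=CC(=O)C(C)C(O)[C@@H](O[Si](C)(C)C(C)(C)C)CC(C)=C | intermediate
9 | (5S)-5-(tert-butyldimethylsilyloxy)-6-hydroxy-3,7-dimethylcyclohept-2-en-1-one | CC(C)(C)[Si](C)(C)O[C@H]1CC(C)=CC(=O)C(C)C1O | intermediate
10 | C5 methanesulfonate of 9 | CC(C)(C)[Si](C)(C)O[C@H]1CC(C)=CC(=O)C(C)C1OS(C)(=O)=O | intermediate
11 | (S)-4-(tert-butyldimethylsilyloxy)-2,6-dimethylcyclohepta-2,6-dien-1-one | CC(C)(C)[Si](C)(C)O[C@H]1CC(C)=CC(=O)C(C)=C1 | intermediate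
12 | 3-methylbut-1-yne | CC(C)C#C | starting material
13 | 2-bromo-3-methylbut-1-ene | CC(C)C(Br)=C | intermediate
14 | acetaldehyde | CC=O | starting material
15 | (3-methylbut-1-en-2-yl)magnesium bromide | CC(C)C(=C)[Mg]Br | intermediate
16 | bromomagnesium C1=C10 dienolate of the conjugate adduct (6α-OTBS, 5β-alkenyl) | CC(C)(C)[Si](C)(C)O[C@H]1CC(C)=CC(O[Mg]Br)=C(C)[C@@H]1C(=C)C(C)C | intermediate
17 | (5S,6S,7R)-5-(tert-butyldimethylsilyloxy)-7-(1-hydroxyethyl)-3,7-dimethyl-6-(3-methylbut-1-en-2-yl)cyclohept-2-en-1-one | CC(C)(C)[Si](C)(C)O[C@H]1CC(C)=CC(=O)[C@@](C)(C(C)O)[C@@H]1C(=C)C(C)C | intermediate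
18 | (5S,6S,7R)-7-acetyl-5-(tert-butyldimethylsilyloxy)-3,7-dimethyl-6-(3-methylbut-1-en-2-yl)cyclohept-2-en-1-one | CC(C)(C)[Si](C)(C)O[C@H]1CC(C)=CC(=O)[C@@](C)(C(C)=O)[C@@H]1C(=C)C(C)C | intermediate
19 | 1,2,4-trioxolane (ozonide) of the side-chain alkene of 18 | CC(C)(C)[Si](C)(C)O[C@H]1CC(C)=CC(=O)[C@@](C)(C(C)=O)[C@@H]1C2(C(C)C)OCOO2 | intermediate
20 | (5S,6S,7R)-7-acetyl-5-(tert-butyldimethylsilyloxy)-3,7-dimethyl-6-(2-methylpropanoyl)cyclohept-2-en-1-one | CC(C)(C)[Si](C)(C)O[C@H]1CC(C)=CC(=O)[C@@](C)(C(C)=O)[C@@H]1C(=O)C(C)C | intermediate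
21 | C2=C3 lithium enolate of 20 | CC(C)(C)[Si](C)(C)O[C@H]1CC(C)=CC(=O)[C@@](C)(C(=C)O[Li])[C@@H]1C(=O)C(C)C | intermediate
22 | lithium C4 alkoxide of 23 | CC(C)(C)[Si](C)(C)O[C@H]1CC(C)=CC(=O)[C@@]2(C)C(=O)C[C@@](O[Li])(C(C)C)[C@H]12 | intermediate
23 | 6α-(tert-butyldimethylsilyloxy)-4β-hydroxy-5αH-dauc-8-ene-2,10-dione | CC(C)(C)[Si](C)(C)O[C@H]1CC(C)=CC(=O)[C@@]2(C)C(=O)C[C@@](O)(C(C)C)[C@H]12 | intermediate
24 | tetramethylammonium C4-alkoxy(diacetoxy)borohydride of 23 | CC(C)(C)[Si](C)(C)O[C@H]1CC(C)=CC(=O)[C@@]2(C)C(=O)C[C@@](O[BH-](OC(C)=O)OC(C)=O)(C(C)C)[C@H]12.C[N+](C)(C)C | intermediate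
25 | 6α-(tert-butyldimethylsilyloxy)-2α,4β-dihydroxy-5αH-dauc-8-en-10-one | CC(C)(C)[Si](C)(C)O[C@H]1CC(C)=CC(=O)[C@@]2(C)[C@@H](O)C[C@@](O)(C(C)C)[C@H]12 | intermediate
26 | 2α-acetoxy-6α-(tert-butyldimethylsilyloxy)-4β-hydroxy-5αH-dauc-8-en-10-one | CC(C)(C)[Si](C)(C)O[C@H]1CC(C)=CC(=O)[C@@]2(C)[C@@H](OC(C)=O)C[C@@](O)(C(C)C)[C@H]12 | intermediate
27 | 2α-acetoxy-6α-(tert-butyldimethylsilyloxy)-5αH-dauc-8-ene-4β,10β-diol | CC(C)(C)[Si](C)(C)O[C@H]1CC(C)=C[C@H](O)[C@@]2(C)[C@@H](OC(C)=O)C[C@@](O)(C(C)C)[C@H]12 | intermediate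
28 | 2α-acetoxy-10β-benzoyloxy-6α-(tert-butyldimethylsilyloxy)-5αH-dauc-8-en-4β-ol | CC(C)(C)[Si](C)(C)O[C@H]1CC(C)=C[C@H](OC(=O)c3ccccc3)[C@@]2(C)[C@@H](OC(C)=O)C[C@@](O)(C(C)C)[C@H]12 | intermediate
29 | 2α-acetoxy-10β-benzoyloxy-5αH-dauc-8-ene-4β,6α-diol | O[C@H]1CC(C)=C[C@H](OC(=O)c3ccccc3)[C@@]2(C)[C@@H](OC(C)=O)C[C@@](O)(C(C)C)[C@H]12 | intermediate
30 | angelic acid, (Z)-2-methylbut-2-enoic acid | C/C=C(/C)C(=O)O | starting material
31 | angelic 2,4,6-trichlorobenzoic anhydride | C/C=C(/C)C(=O)OC(=O)c1c(Cl)cc(Cl)cc1Cl | intermediate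
32 | 2α-acetoxy-6α-angeloyloxy-10β-benzoyloxy-5αH-dauc-8-en-4β-ol (CNP0248576.1) | C/C=C(/C)C(=O)O[C@H]1CC(C)=C[C@H](OC(=O)c2ccccc2)[C@@]2(C)[C@@H](OC(C)=O)C[C@@](O)(C(C)C)[C@H]12 | target

Total step count: 17. Longest linear sequence: 16 steps (steps 1–6 and 8–17).

Steps most likely to fail

Step 11 (aldol ring closure).
- **What may go wrong:** Proton transfer from C5–H to enolate 21 could be followed by β-elimination of the C6 silyloxy group. The aldolate could revert or lose water on warming. The enolate could add to the wrong face of the C4 ketone.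
- **Fallback:** It sets out from 20. Soft enolisation of the unhindered acetyl group with Me3SiOTf and Et3N in CH2Cl2 gives the C2 trimethylsilyl enol ether F1. This is isolated and closed with TiCl4 in CH2Cl2 at −78 °C in an intramolecular Mukaiyama aldol addition. No free base is present and the titanium aldolate resists reversal. Aqueous work-up comes back to the route at 23.

Step 8 (conjugate addition with aldol trapping).
- **What may go wrong:** The hindered tetrasubstituted enolate may exchange protons with acetaldehyde. The aldolate may revert before the quench. 1,2-Addition or deprotonation at C7 may compete with conjugate addition.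
- **Fallback:** It sets out from 11 and separates the two bond formations. The copper-mediated addition of 15 is run in the presence of Me3SiCl, which speeds up the 1,4-addition and traps the product as the trimethylsilyl dienol ether F2. This is isolated and then joined to 14 with TiCl4 in CH2Cl2 at −78 °C in a Mukaiyama aldol addition, again anti to the 5β-alkenyl group. The sequence comes back to the route at 17.

Step 5 (ring-closing metathesis).
- **What may go wrong:** Turnover may be slow at the electron-poor vinyl ketone and the 1,1-disubstituted alkene, with dimerisation or catalyst decay before the trisubstituted seven-membered enone forms.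
- **Fallback:** It sets out from 8. Luche reduction (NaBH4, CeCl3·7H2O, MeOH) gives (6S)-6-(tert-butyldimethylsilyloxy)-4,8-dimethylnona-1,8-diene-3,5-diol F3, whose allylic alcohol terminus is a more willing metathesis partner. Ring-closing metathesis with the second-generation Grubbs catalyst gives (5S)-5-(tert-butyldimethylsilyloxy)-3,7-dimethylcyclohept-2-ene-1,6-diol F4. MnO2 in CH2Cl2 then oxidises only the allylic alcohol and comes back to the route at 9.

Further compounds
F1 | step 11 | C2 trimethylsilyl enol ether of 20 | CC(C)(C)[Si](C)(C)O[C@H]1CC(C)=CC(=O)[C@@](C)(C(=C)O[Si](C)(C)C)[C@@H]1C(=O)C(C)C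
F2 | step 8 | trimethylsilyl dienol ether of the conjugate adduct of 11 and 15 | CC(C)(C)[Si](C)(C)O[C@H]1CC(C)=CC(O[Si](C)(C)C)=C(C)[C@@H]1C(=C)C(C)C
F3 | step 5 | (6S)-6-(tert-butyldimethylsilyloxy)-4,8-dimethylnona-1,8-diene-3,5-diol | C=CC(O)C(C)C(O)[C@@H](O[Si](C)(C)C(C)(C)C)CC(C)=C
F4 | step 5 | (5S)-5-(tert-butyldimethylsilyloxy)-3,7-dimethylcyclohept-2-ene-1,6-diol | CC(C)(C)[Si](C)(C)O[C@H]1CC(C)=CC(O)C(C)C1O
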